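The route rests on making the bond between C2 of the pyranone ring (ring C) and C1' of ring B by a one-pot C–H zincation/Negishi arylation. It exploits the C2–H of the chromone, the most acidic C–H of the molecule (on the carbon between O1 and C3, β to the C4 carbonyl), so the complete A/C bicycle needs no halogen handle. The precursor is 7-methoxy-5-prenyloxychromone: its prenyl ether masks the chelated 5-OH during metalation and afterwards migrates from O5 to C8 by a europium-catalysed Claisen–Cope rearrangement, which places the prenyl group and frees the 5-OH in the last step. Ring B enters as unprotected 4-bromo-3-methoxyphenol.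

Key step: step 3

Remark on the chemistry: the target has no stereocentre and no stereogenic double bond (the prenyl alkene carries two methyl groups), so it is achiral and no enantiocontrol is needed. Compounds 1, 4 and 6 are taken as commercially available.

Step 1
Reactants: 1 1-(2,6-dihydroxy-4-methoxyphenyl)ethan-1-one
Product: 3 5-hydroxy-7-methoxy-4H-chromen-4-one, via enaminone 2 (not isolated)
Conditions: DMF-DMA (2.5 equiv), toluene, 90 °C; then 2 M HCl, CH2Cl2, 40 °C
Reagents that add atoms: N,N-dimethylformamide dimethyl acetal, COC(OC)N(C)C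
Why: Enaminone chromone synthesis (condensation of the acetyl CH3 with DMF-DMA, then acid-promoted intramolecular oxa-Michael addition and loss of dimethylamine), and because 1 is symmetric, closure through either ortho-OH should give the same chromone with the other OH left as the chelated 5-OH.

Step 2
Reactants: 3 5-hydroxy-7-methoxy-4H-chromen-4-one; 4 1-bromo-3-methylbut-2-ene (prenyl bromide)
Product: 5 7-methoxy-5-[(3-methylbut-2-en-1-yl)oxy]-4H-chromen-4-one
Conditions: K2CO3, Bu4NI (cat.), DMF, 50 °C
Reagents that add atoms: none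
Why: Williamson etherification (SN2 at the primary allylic bromide) of the only OH, where the polar aprotic medium, iodide catalysis and mild heating should overcome the chelation of the 5-OH and favour O- over C-alkylation.

Step 3
Reactants: 5 7-methoxy-5-[(3-methylbut-2-en-1-yl)oxy]-4H-chromen-4-one; 6 4-bromo-3-methoxyphenol
Product: 9 2-(4-hydroxy-2-methoxyphenyl)-7-methoxy-5-[(3-methylbut-2-en-1-yl)oxy]-4H-chromen-4-one, via bis(chromon-2-yl)zinc 7 (not isolated), via magnesium phenoxide 8 (not isolated)
Conditions: 5 (1.2 equiv), TMP2Zn·2MgCl2·2LiCl (0.6 equiv), THF, −30 °C; then 8 [from 6, MeMgCl (1.0 equiv), THF, 0 °C], Pd(OAc)2 (2 mol%), SPhos (4 mol%), 50 °C; aq. NH4Cl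
Reagents that add atoms: none
Why: The MgCl2/LiCl-activated zinc amide complexes the C4 carbonyl (held also by O5) and removes the C2–H of ring C to give diheteroarylzinc 7; Pd(0)/SPhos then inserts into the C–Br bond of phenoxide 8, and transmetalation from zinc followed by reductive elimination should form the C2–C1' bond. The closest known reaction type is the Lewis-acid-triggered C2 zincation of chromones with TMP-zinc bases followed by Negishi arylation to flavones, together with Negishi couplings of aryl halides that bear acidic OH groups. No ring is closed and no stereocentre is formed. The step needs metalation at C2 rather than at C3 of ring C or at C6–H/C8–H of ring A; Lewis-acid complexation of the carbonyl disfavours carbonyl-directed C3 metalation, and the mild zinc amide should not ortho-metalate the alkoxyarene positions at −30 °C. The phenol is delivered as its magnesium phenoxide so that it cannot protonate the C–Zn bond, and bromophenoxides are routine oxidative-addition partners. Palladium must also choose the C–Br bond over ionization of the 5-O-prenyl ether, which the fast oxidative addition of the SPhos catalyst and the hindered trisubstituted allyl unit should secure.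

Step 4
Reactants: 9 2-(4-hydroxy-2-methoxyphenyl)-7-methoxy-5-[(3-methylbut-2-en-1-yl)oxy]-4H-chromen-4-one
Product: 12 5-hydroxy-2-(4-hydroxy-2-methoxyphenyl)-7-methoxy-8-(3-methylbut-2-en-1-yl)-4H-chromen-4-one, via ortho-dienone 10 (not isolated), via para-dienone 11 (not isolated)
Conditions: Eu(fod)3 (10 mol%), NaHCO3, PhCl, 85 °C
Reagents that add atoms: none
Why: Europium(III)-catalysed para-Claisen–Cope rearrangement of a 5-O-prenylflavonoid, in which Eu chelated between O4 and O5 accelerates the [3,3] shift to C6 (dienone 10, 1,1-dimethylallyl), a second [3,3] (Cope) shift carries the chain to C8 as a normal prenyl group (dienone 11), and enolization restores ring A with the chelated 5-OH, so the transient sp3 centres at C6 and C8 are lost and no stereocentre remains.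

Compound list
1 | 1-(2,6-dihydroxy-4-methoxyphenyl)ethan-1-one | CC(=O)c1c(O)cc(OC)cc1O | starting material
2 | (E)-1-(2,6-dihydroxy-4-methoxyphenyl)-3-(dimethylamino)prop-2-en-1-one (not isolated) | CN(C)/C=C/C(=O)c1c(O)cc(OC)cc1O | intermediate
3 | 5-hydroxy-7-methoxy-4H-chromen-4-one | COc1cc(O)c2c(c1)occc2=O | intermediate
4 | 1-bromo-3-methylbut-2-ene (prenyl bromide) | CC(C)=CCBr | starting material
5 | 7-methoxy-5-[(3-methylbut-2-en-1-yl)oxy]-4H-chromen-4-one | COc1cc(OCC=C(C)C)c2c(c1)occc2=O | intermediate
6 | 4-bromo-3-methoxyphenol | COc1cc(O)ccc1Br | starting material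
7 | bis{7-methoxy-5-[(3-methylbut-2-en-1-yl)oxy]-4-oxo-4H-chromen-2-yl}zinc (not isolated) | COc1cc(OCC=C(C)C)c2c(c1)oc([Zn]c1cc(=O)c3c(OCC=C(C)C)cc(OC)cc3o1)cc2=O | intermediate
8 | chloromagnesium 4-bromo-3-methoxyphenoxide (not isolated) | COc1cc(O[Mg]Cl)ccc1Br | intermediate
9 | 2-(4-hydroxy-2-methoxyphenyl)-7-methoxy-5-[(3-methylbut-2-en-1-yl)oxy]-4H-chromen-4-one | COc1cc(O)ccc1-c1cc(=O)c2c(OCC=C(C)C)cc(OC)cc2o1 | intermediate
10 | 2-(4-hydroxy-2-methoxyphenyl)-7-methoxy-6-(2-methylbut-3-en-2-yl)-4H-chromene-4,5(6H)-dione (racemic at C6, not isolated) | COc1cc(O)ccc1C1=CC(=O)C2=C(O1)C=C(OC)C(C(C)(C)C=C)C2=O | intermediate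
11 | 2-(4-hydroxy-2-methoxyphenyl)-7-methoxy-8-(3-methylbut-2-en-1-yl)-4H-chromene-4,5(8H)-dione (racemic at C8, not isolated) | COc1cc(O)ccc1C1=CC(=O)C2=C(O1)C(CC=C(C)C)C(OC)=CC2=O | intermediate
12 | 5-hydroxy-2-(4-hydroxy-2-methoxyphenyl)-7-methoxy-8-(3-methylbut-2-en-1-yl)-4H-chromen-4-one | COc1cc(O)ccc1-c1cc(=O)c2c(O)cc(OC)c(CC=C(C)C)c2o1 | target

Total step count: 4. Longest linear sequence: 4 steps (1 → 3 → 5 → 9 → 12).

Steps most likely to fail

Step 3. The cross-coupling half may stall: incompletely deprotonated phenol could protonate the C–Zn bond, or oxidative addition into the very electron-rich, aggregated bromophenoxide could be slow enough for palladium to ionize the prenyl ether instead. The fallback sets out from 6 and 5 and comes back at 9, and replaces the phenoxide by a silyl-protected partner. Compound 6 is silylated (TBSCl, imidazole, DMF) to tert-butyl(4-bromo-3-methoxyphenoxy)dimethylsilane F1. Zinc reagent 7, made from 5 as in step 3, is coupled with F1 (Pd(OAc)2, SPhos, THF, 50 °C) to give 2-{4-[(tert-butyldimethylsilyl)oxy]-2-methoxyphenyl}-7-methoxy-5-[(3-methylbut-2-en-1-yl)oxy]-4H-chromen-4-one F2. Desilylation (TBAF, THF, 0 °C) then gives 9.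

Step 4. The ortho-dienone may enolize before the Cope shift, stranding the chain on C6 as a 1,1-dimethylallyl group, or the Lewis acid may ionize the allyl ether with loss of the prenyl group. The fallback sets out from 1 and 4 and comes back at 12; it puts the prenyl group on carbon first and fixes the regiochemistry by steric differentiation of the two OH groups.
- C-Prenylation of symmetric 1 (4, 10% aq. KOH, 0 °C) should give 1-[2,6-dihydroxy-4-methoxy-3-(3-methylbut-2-en-1-yl)phenyl]ethan-1-one F3.
- MOMCl/iPr2NEt (CH2Cl2, 0 °C) should protect the less hindered OH remote from the prenyl group, giving 1-[2-hydroxy-4-methoxy-6-(methoxymethoxy)-3-(3-methylbut-2-en-1-yl)phenyl]ethan-1-one F4.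
- DMF-DMA (toluene, 90 °C) gives the enaminone (E)-3-(dimethylamino)-1-[2-hydroxy-4-methoxy-6-(methoxymethoxy)-3-(3-methylbut-2-en-1-yl)phenyl]prop-2-en-1-one F5, which should close on silica gel or in AcOH to 7-methoxy-5-(methoxymethoxy)-8-(3-methylbut-2-en-1-yl)-4H-chromen-4-one F6.
- Zincation as in step 3 gives bis[7-methoxy-5-(methoxymethoxy)-8-(3-methylbut-2-en-1-yl)-4-oxo-4H-chromen-2-yl]zinc F7, and Negishi coupling with 8 gives 2-(4-hydroxy-2-methoxyphenyl)-7-methoxy-5-(methoxymethoxy)-8-(3-methylbut-2-en-1-yl)-4H-chromen-4-one F8.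
- HCl/MeOH (40 °C) then gives 12.

Step 2. Alkylation of the strongly chelated 5-OH may be sluggish and allow C-alkylation of ring A by the ambident phenoxide. The fallback sets out from 3 and comes back at 5: Mitsunobu etherification with 3-methylbut-2-en-1-ol (PPh3, DIAD, THF, 0 °C to rt), which activates the alcohol instead of relying on the poorly nucleophilic phenoxide, and makes no new compound.

Further compounds
F1 | step 3 | tert-butyl(4-bromo-3-methoxyphenoxy)dimethylsilane | COc1cc(O[Si](C)(C)C(C)(C)C)ccc1Br
F2 | step 3 | 2-{4-[(tert-butyldimethylsilyl)oxy]-2-methoxyphenyl}-7-methoxy-5-[(3-methylbut-2-en-1-yl)oxy]-4H-chromen-4-one | COc1cc(O[Si](C)(C)C(C)(C)C)ccc1-c1cc(=O)c2c(OCC=C(C)C)cc(OC)cc2o1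
F3 | step 4 | 1-[2,6-dihydroxy-4-methoxy-3-(3-methylbut-2-en-1-yl)phenyl]ethan-1-one | CC(=O)c1c(O)cc(OC)c(CC=C(C)C)c1O
F4 | step 4 | 1-[2-hydroxy-4-methoxy-6-(methoxymethoxy)-3-(3-methylbut-2-en-1-yl)phenyl]ethan-1-one | CC(=O)c1c(OCOC)cc(OC)c(CC=C(C)C)c1O
F5 | step 4 | (E)-3-(dimethylamino)-1-[2-hydroxy-4-methoxy-6-(methoxymethoxy)-3-(3-methylbut-2-en-1-yl)phenyl]prop-2-en-1-one | CN(C)/C=C/C(=O)c1c(OCOC)cc(OC)c(CC=C(C)C)c1O
F6 | step 4 | 7-methoxy-5-(methoxymethoxy)-8-(3-methylbut-2-en-1-yl)-4H-chromen-4-one | COCOc1cc(OC)c(CC=C(C)C)c2occc(=O)c12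
F7 | step 4 | bis[7-methoxy-5-(methoxymethoxy)-8-(3-methylbut-2-en-1-yl)-4-oxo-4H-chromen-2-yl]zinc | COCOc1cc(OC)c(CC=C(C)C)c2oc([Zn]c3cc(=O)c4c(OCOC)cc(OC)c(CC=C(C)C)c4o3)cc(=O)c12
F8 | step 4 | 2-(4-hydroxy-2-methoxyphenyl)-7-methoxy-5-(methoxymethoxy)-8-(3-methylbut-2-en-1-yl)-4H-chromen-4-one | COCOc1cc(OC)c(CC=C(C)C)c2oc(-c3ccc(O)cc3OC)cc(=O)c12
F0 | step 2 | none | none
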